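**Strategy.** The C8(O)–C9H2–C10(Me)=C1 segment of the ten-membered carbocycle is read as the homoallylic product of a cyclopropylcarbinyl cation. The precursor is a nine-membered ring (C1–C8 and C10) that carries a cis-fused cyclopropane (C8–C9–C10) and a C1 carbinol anti to its methylene group. Ionisation at C1 cleaves the internal C8–C10 bond: the ring grows by the single carbon C9, the E C1=C10 olefin forms stereospecifically and methacrylate enters at C8 with inversion. The bicyclo[7.1.0]decane is assembled from an Evans succinate aldol lactone by two Nozaki–Hiyama–Kishi couplings and a hydroxyl-directed cyclopropanation.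

Key step: step 16

Remark: C-locants in names and reasons are the germacrane locants of the target (C1–C10 ring carbons; C11–C13 lactone carbons; C14 methyl on C10; C15 formyl carbon on C4).
Remark: the chiral ligands in steps 6, 14 and 15 are meant as the enantiomers that deliver the configurations drawn in the SMILES.

Step 1
Reactants: 1 4-[(tert-butyldimethylsilyl)oxy]but-2-yn-1-ol
Product: 2 (Z)-4-[(tert-butyldimethylsilyl)oxy]-3-iodobut-2-en-1-ol
Conditions: Red-Al, THF, 0 °C; then I2, −78 °C → rt
Reagents that add atoms: iodine, II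
Why: Hydroxyl-directed trans-hydroalumination of the propargylic alcohol puts aluminium on the distal alkyne carbon and iodinolysis with retention gives the Z iodoalkene, which fixes the later C4=C5 geometry (C15 trans to C6).

Step 2
Reactants: 2 (Z)-4-[(tert-butyldimethylsilyl)oxy]-3-iodobut-2-en-1-ol
Product: 3 (Z)-4-[(tert-butyldimethylsilyl)oxy]-3-iodobut-2-enal
Conditions: activated MnO2, CH2Cl2, rt
Reagents that add atoms: none
Why: Allylic alcohol oxidation with manganese dioxide is neutral and should leave the Z β-iodo enal geometry untouched.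

Step 3
Reactants: 4 (S)-4-benzyl-1,3-oxazolidin-2-one; 5 methyl 4-chloro-4-oxobutanoate
Product: 6 methyl 4-[(S)-4-benzyl-2-oxo-1,3-oxazolidin-3-yl]-4-oxobutanoate
Conditions: n-BuLi, THF, −78 °C; then 5
Reagents that add atoms: none
Why: N-acylation of the lithiated oxazolidinone by the acid chloride gives the succinate imide for the auxiliary-controlled aldol.

Step 4
Reactants: 3 (Z)-4-[(tert-butyldimethylsilyl)oxy]-3-iodobut-2-enal; 6 methyl 4-[(S)-4-benzyl-2-oxo-1,3-oxazolidin-3-yl]-4-oxobutanoate
Product: 8 trans-lactone imide (C6 iodoalkenyl arm; C7 acyl oxazolidinone), via syn-aldol adduct 7 (not isolated)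
Conditions: Bu2BOTf, i-Pr2NEt, CH2Cl2, −78 → 0 °C; pH 7 buffer, MeOH, H2O2; then PPTS (cat.), PhMe, 60 °C
Reagents that add atoms: none
Why: Evans syn-aldol reaction, in which the Z boron enolate of the imide adds through a Zimmerman–Traxler chair on the face left open by the benzyl group and so sets C6 and C7 together, followed by 5-exo lactonisation of the C6 hydroxyl onto the methyl ester to give the 6,7-trans lactone.

Step 5
Reactants: 9 3-[(4-methoxybenzyl)oxy]propan-1-ol
Product: 10 3-[(4-methoxybenzyl)oxy]propanal
Conditions: Dess–Martin periodinane, NaHCO3, CH2Cl2, 0 °C → rt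
Reagents that add atoms: none
Why: Dess–Martin oxidation gives the sensitive β-alkoxy aldehyde under buffered conditions for immediate use.

Step 6
Reactants: 8 trans-lactone imide; 10 3-[(4-methoxybenzyl)oxy]propanal
Product: 11 C3 allylic alcohol (lactone imide with the C1–C3 chain on C4)
Conditions: CrCl2, NiCl2 (cat.), chiral oxazoline–sulfonamide ligand, Et3N, THF, rt
Reagents that add atoms: none
Why: Nozaki–Hiyama–Kishi coupling, in which the alkenylchromium formed from the iodide adds only to the aldehyde (imide and lactone are inert) with retention of the Z geometry, and the chromium-bound chiral ligand selects the aldehyde face that gives the C3 carbinol of the target.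

Step 7
Reactants: 11 C3 allylic alcohol
Product: 12 C3 tert-butyldimethylsilyl ether
Conditions: TBSOTf, 2,6-lutidine, CH2Cl2, −78 °C
Reagents that add atoms: tert-butyldimethylsilyl triflate, CC(C)(C)[Si](C)(C)OS(=O)(=O)C(F)(F)F
Why: Silylation of the hindered secondary allylic alcohol protects C3 for the carbanion and cation chemistry that follows.

Step 8
Reactants: 12 C3 tert-butyldimethylsilyl ether
Product: 13 S-ethyl thioester at C8
Conditions: EtSH, n-BuLi, THF, −78 → 0 °C
Reagents that add atoms: ethanethiol, CCS
Why: Thiolate acyl substitution occurs at the exocyclic imide carbonyl (the most electrophilic acyl group) and releases the auxiliary without forming a free C8 alkoxide that could translactonise.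

Step 9
Reactants: 13 S-ethyl thioester at C8
Product: 14 C8 aldehyde (β-formyl lactone)
Conditions: Et3SiH, 10% Pd/C, acetone, rt
Reagents that add atoms: none
Why: Fukuyama reduction converts the thioester to the aldehyde without touching the lactone, the silyl and benzyl ethers or the trisubstituted alkene.

Step 10
Reactants: 14 C8 aldehyde
Product: 15 (Z)-vinyl iodide (C7–CH=C(I)CH3)
Conditions: EtPPh3I, n-BuLi, THF; I2, −78 °C; NaHMDS, −20 °C; then 14, −78 → −20 °C
Reagents that add atoms: ethyltriphenylphosphonium iodide, CC[P+](c1ccccc1)(c1ccccc1)c1ccccc1.[I-]; iodine, II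
Why: Stork–Zhao-type Wittig olefination with the α-iodo ethylidene ylide gives the Z trisubstituted alkenyl iodide (iodine cis to C7), which brings in C10 and C14 and fixes the cis ring olefin of the nine-membered ring.

Step 11
Reactants: 15 (Z)-vinyl iodide
Product: 18 α-methylene lactone vinyl iodide, via Mannich base 16 (not isolated), via methiodide 17 (not isolated)
Conditions: LiHMDS, THF, −78 °C; CH2=NMe2+ I−, −78 → 0 °C; MeI, THF/MeOH, rt; aq NaHCO3
Reagents that add atoms: N,N-dimethylmethyleneiminium iodide, C=[N+](C)C.[I-]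
Why: Eschenmoser methylenation (lactone enolate Mannich reaction, N-methylation and β-elimination) installs C13 after the last ylide step and leaves C7 untouched because only C11 is enolised.

Step 12
Reactants: 18 α-methylene lactone vinyl iodide
Product: 19 C1 primary alcohol
Conditions: DDQ, CH2Cl2/pH 7 buffer, 0 °C
Reagents that add atoms: none
Why: Oxidative cleavage of the 4-methoxybenzyl ether by DDQ frees only the C1 hydroxyl in the presence of the silyl ethers, the vinyl iodide and the methylene lactone.

Step 13
Reactants: 19 C1 primary alcohol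
Product: 20 C1 aldehyde (seco precursor)
Conditions: Dess–Martin periodinane, NaHCO3, CH2Cl2, 0 °C
Reagents that add atoms: none
Why: Buffered Dess–Martin oxidation gives the β-silyloxy aldehyde without β-elimination.

Step 14
Reactants: 20 C1 aldehyde
Product: 21 nine-membered allylic alcohol (C1 hydroxyl; Z C8=C10)
Conditions: CrCl2, NiCl2 (cat.), chiral oxazoline–sulfonamide ligand, Et3N, THF/DMF, high dilution (slow addition), rt
Reagents that add atoms: none
Why: Intramolecular Nozaki–Hiyama–Kishi reaction closes the nine-membered ring by addition of the C10 alkenylchromium to the C1 aldehyde, a ring size for which this reaction type is known, with retention of the Z olefin and with the chiral ligand on chromium setting the C1 carbinol.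

Step 15
Reactants: 21 nine-membered allylic alcohol
Product: 22 anti-cyclopropylcarbinol (bicyclo[7.1.0]decane; cyclopropane C8–C9–C10)
Conditions: Et2Zn, CH2I2, DME, chiral butylboronate tartramide (dioxaborolane) ligand, CH2Cl2, −10 → 20 °C
Reagents that add atoms: diiodomethane, ICI
Why: Hydroxyl-directed Simmons–Smith cyclopropanation, in which the zinc alkoxide at C1 delivers methylene only to the adjacent C8=C10 bond (the silylated C4=C5 olefin and the electron-poor methylene lactone do not react), stereospecifically cis and on the face that leaves the hydroxyl trans to the new CH2 as known for (Z)-cyclonon-2-enols and reinforced by the matched chiral ligand, which sets C8 and C10 of the cyclopropane.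

Step 16
Reactants: 22 anti-cyclopropylcarbinol
Product: 24 ten-membered C8 methacrylate bis-silyl ether, via C1 mesylate 23 (not isolated)
Conditions: Ms2O, Et3N, CH2Cl2, −30 °C; then methacrylic acid, sodium methacrylate, BHT, 0 → 25 °C
Reagents that add atoms: sodium methacrylate, C=C(C)C(=O)[O-].[Na+] (in methacrylic acid, C=C(C)C(=O)O)
Why: Ionisation of the C1 mesylate gives a cyclopropylcarbinyl (bicyclobutonium) cation in which the C1–O bond is antiperiplanar to the ring-fusion bond C8–C10, and methacrylate attacks C8 from the rear as that bond breaks, so that the nine-membered ring opens to the ten-membered ring with C9 as the new ring member. The closest known reaction type is the cyclopropylcarbinyl–homoallyl rearrangement (Julia olefin synthesis) in its solvolytic, stereospecific medium-ring form, in which bicyclo[n.1.0]alkan-2-yl esters with the leaving group anti to the cyclopropane give trans-cycloalk-3-enyl products. No ring is closed, since the ten-membered ring arises by cleavage of the zero bridge of the bicyclo[7.1.0]decane. The C8 stereocentre is set by inversion at the cyclopropane carbon, that is by the cyclopropane face fixed in step 15, and the E geometry of C1=C10 by the anti relation between the C1 leaving group and the cyclopropane methylene, which places C2 and C9 on opposite sides as the π bond forms. The step needs cleavage of the internal C8–C10 bond and not of the external C9–C10 bond, and capture at C8 and not at C1 or C10; the secondary character of C8 against primary C9, the release of cyclopropane strain into a low-strain (E,Z)-cyclodeca-1,5-diene and the buffered carboxylic acid medium are relied on for this.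

Step 17
Reactants: 24 ten-membered C8 methacrylate bis-silyl ether
Product: 25 C3,C15 diol
Conditions: HF·pyridine, pyridine, THF, 0 °C → rt
Reagents that add atoms: none
Why: Fluoride desilylation removes both silyl ethers under buffered conditions that the methacrylate, the lactone and the 1,5-diene tolerate.

Step 18
Reactants: 25 C3,C15 diol
Product: 26 C15 enal (1,10-deoxy target)
Conditions: TEMPO (cat.), PhI(OAc)2, CH2Cl2, rt
Reagents that add atoms: none
Why: Oxoammonium (TEMPO) oxidation is selective for the primary allylic C15 hydroxyl over the secondary C3 hydroxyl and gives the conjugated aldehyde without change at C4=C5.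

Step 19
Reactants: 26 C15 enal
Product: 27 CNP0534814.1 (target)
Conditions: mCPBA, NaHCO3, CH2Cl2, 0 °C
Reagents that add atoms: 3-chloroperoxybenzoic acid, OOC(=O)c1cccc(Cl)c1
Why: Prilezhaev epoxidation attacks the only electron-rich olefin (C1=C10; the enal, methacrylate and methylene lactone double bonds are deactivated) from the outer face of the E olefin in the ring conformer with C14 syn to the C8 ester, which should give stereospecifically the trans 1β,10α-epoxide (1R,10R).

**Compound list**

1 | 4-[(tert-butyldimethylsilyl)oxy]but-2-yn-1-ol | OCC#CCO[Si](C)(C)C(C)(C)C | starting material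
2 | (Z)-4-[(tert-butyldimethylsilyl)oxy]-3-iodobut-2-en-1-ol | OC/C=C(\I)CO[Si](C)(C)C(C)(C)C | intermediate
3 | (Z)-4-[(tert-butyldimethylsilyl)oxy]-3-iodobut-2-enal | O=C/C=C(\I)CO[Si](C)(C)C(C)(C)C | intermediate
4 | (S)-4-benzyl-1,3-oxazolidin-2-one | O=C1N[C@@H](Cc2ccccc2)CO1 | starting material
5 | methyl 4-chloro-4-oxobutanoate | COC(=O)CCC(Cl)=O | starting material
6 | methyl 4-[(S)-4-benzyl-2-oxo-1,3-oxazolidin-3-yl]-4-oxobutanoate | COC(=O)CCC(=O)N1[C@@H](Cc2ccccc2)COC1=O | intermediate
7 | syn-aldol adduct, methyl (3S,4S,5Z)-3-{[(S)-4-benzyl-2-oxo-1,3-oxazolidin-3-yl]carbonyl}-7-[(tert-butyldimethylsilyl)oxy]-4-hydroxy-6-iodohept-5-enoate | COC(=O)C[C@H](C(=O)N1[C@@H](Cc2ccccc2)COC1=O)[C@H](O)/C=C(\I)CO[Si](C)(C)C(C)(C)C | intermediate (not isolated)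
8 | trans-lactone imide, (S)-4-benzyl-3-{[(2S,3S)-2-[(Z)-3-(tert-butyldimethylsilyloxy)-2-iodoprop-1-enyl]-5-oxooxolan-3-yl]carbonyl}-1,3-oxazolidin-2-one (C6, C7 as in the target) | O=C1C[C@H](C(=O)N2[C@@H](Cc3ccccc3)COC2=O)[C@@H](/C=C(\I)CO[Si](C)(C)C(C)(C)C)O1 | intermediate
9 | 3-[(4-methoxybenzyl)oxy]propan-1-ol | OCCCOCc1ccc(OC)cc1 | starting material
10 | 3-[(4-methoxybenzyl)oxy]propanal | O=CCCOCc1ccc(OC)cc1 | intermediate
11 | C3 allylic alcohol: lactone imide 8 in which iodine is replaced by CH(OH)CH2CH2O-PMB (Z olefin kept; C3 as in the target) | O=C1C[C@H](C(=O)N2[C@@H](Cc3ccccc3)COC2=O)[C@@H](/C=C(\[C@@H](O)CCOCc3ccc(OC)cc3)CO[Si](C)(C)C(C)(C)C)O1 | intermediate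
12 | C3 tert-butyldimethylsilyl ether of 11 | O=C1C[C@H](C(=O)N2[C@@H](Cc3ccccc3)COC2=O)[C@@H](/C=C(\[C@@H](O[Si](C)(C)C(C)(C)C)CCOCc3ccc(OC)cc3)CO[Si](C)(C)C(C)(C)C)O1 | intermediate
13 | S-ethyl thioester at C8 (trans-lactone; C7 bears C(=O)SEt) | O=C1C[C@H](C(=O)SCC)[C@@H](/C=C(\[C@@H](O[Si](C)(C)C(C)(C)C)CCOCc2ccc(OC)cc2)CO[Si](C)(C)C(C)(C)C)O1 | intermediate
14 | C8 aldehyde (trans-lactone; C7 bears CHO) | O=C1C[C@H](C=O)[C@@H](/C=C(\[C@@H](O[Si](C)(C)C(C)(C)C)CCOCc2ccc(OC)cc2)CO[Si](C)(C)C(C)(C)C)O1 | intermediate
15 | (Z)-vinyl iodide (trans-lactone; C7 bears (Z)-CH=C(I)CH3) | O=C1C[C@H](/C=C(\I)C)[C@@H](/C=C(\[C@@H](O[Si](C)(C)C(C)(C)C)CCOCc2ccc(OC)cc2)CO[Si](C)(C)C(C)(C)C)O1 | intermediate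
16 | Mannich base (C11 dimethylaminomethyl lactone, C11 epimers) | O=C1C(CN(C)C)[C@H](/C=C(\I)C)[C@@H](/C=C(\[C@@H](O[Si](C)(C)C(C)(C)C)CCOCc2ccc(OC)cc2)CO[Si](C)(C)C(C)(C)C)O1 | intermediate (not isolated)
17 | methiodide of 16 (trimethylammoniomethyl lactone iodide) | O=C1C(C[N+](C)(C)C)[C@H](/C=C(\I)C)[C@@H](/C=C(\[C@@H](O[Si](C)(C)C(C)(C)C)CCOCc2ccc(OC)cc2)CO[Si](C)(C)C(C)(C)C)O1.[I-] | intermediate (not isolated)
18 | α-methylene lactone vinyl iodide (C1 O-PMB) | O=C1C(=C)[C@H](/C=C(\I)C)[C@@H](/C=C(\[C@@H](O[Si](C)(C)C(C)(C)C)CCOCc2ccc(OC)cc2)CO[Si](C)(C)C(C)(C)C)O1 | intermediate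
19 | C1 primary alcohol | O=C1C(=C)[C@H](/C=C(\I)C)[C@@H](/C=C(\[C@@H](O[Si](C)(C)C(C)(C)C)CCO)CO[Si](C)(C)C(C)(C)C)O1 | intermediate
20 | C1 aldehyde (seco precursor with C10 vinyl iodide) | O=C1C(=C)[C@H](/C=C(\I)C)[C@@H](/C=C(\[C@@H](O[Si](C)(C)C(C)(C)C)CC=O)CO[Si](C)(C)C(C)(C)C)O1 | intermediate
21 | nine-membered allylic alcohol: (4Z,8Z)-cyclonona-4,8-diene fused to the α-methylene lactone at C6/C7; (1S)-hydroxyl, C3 OTBS, C15 OTBS, C10 methyl | O=C1C(=C)[C@@H]2/C=C(C)\[C@@H](O)C[C@H](O[Si](C)(C)C(C)(C)C)/C(CO[Si](C)(C)C(C)(C)C)=C\[C@H]2O1 | intermediate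
22 | anti-cyclopropylcarbinol: bicyclo[7.1.0]decane with cis-fused cyclopropane C8–C9–C10, C10 methyl, C1 hydroxyl trans to the cyclopropane CH2 | O=C1C(=C)[C@@H]2[C@@H]3C[C@]3(C)[C@@H](O)C[C@H](O[Si](C)(C)C(C)(C)C)/C(CO[Si](C)(C)C(C)(C)C)=C\[C@H]2O1 | intermediate
23 | C1 mesylate of 22 | O=C1C(=C)[C@@H]2[C@@H]3C[C@]3(C)[C@@H](OS(C)(=O)=O)C[C@H](O[Si](C)(C)C(C)(C)C)/C(CO[Si](C)(C)C(C)(C)C)=C\[C@H]2O1 | intermediate (not isolated)
24 | ten-membered C8 methacrylate bis-silyl ether: (1(10)E,4Z)-germacra-1(10),4,11(13)-trien-12,6-olide, 8β-methacryloyloxy, 3β-OTBS, 15-OTBS | C=C(C)C(=O)O[C@@H]1C/C(C)=C/C[C@H](O[Si](C)(C)C(C)(C)C)/C(CO[Si](C)(C)C(C)(C)C)=C\[C@H]2OC(=O)C(=C)[C@@H]21 | intermediate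
25 | C3,C15 diol of 24 | C=C(C)C(=O)O[C@@H]1C/C(C)=C/C[C@H](O)/C(CO)=C\[C@H]2OC(=O)C(=C)[C@@H]21 | intermediate
26 | C15 enal (target lacking the 1,10-epoxide) | C=C(C)C(=O)O[C@@H]1C/C(C)=C/C[C@H](O)/C(C=O)=C\[C@H]2OC(=O)C(=C)[C@@H]21 | intermediate
27 | CNP0534814.1: (1R,3S,6R,7R,8R,10R)-1,10-epoxy-3-hydroxy-15-oxo-germacra-4,11(13)-dien-12,6-olid-8-yl methacrylate | C=C(C)C(=O)O[C@@H]1C[C@@]2(C)O[C@@H]2C[C@H](O)/C(C=O)=C\[C@H]2OC(=O)C(=C)[C@@H]21 | target

**Step count.** Total: 19 steps. Longest linear sequence: 17 steps (1 → 27 through steps 1, 2, 4 and 6–19).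

**Steps most likely to fail**

Step 16 (key step). The delocalised cation may be captured at C1 (return without ring growth) or collapse by bond shift to the tertiary 1-methylcyclobutyl isomer at C10 instead of being captured at C8. The neat carboxylic acid may also cleave the allylic silyl ethers. The fallback sets out from 22 and comes back at 24. It separates ring expansion from acylation: 22 is esterified with 3,5-dinitrobenzoyl chloride and pyridine to the anti 3,5-dinitrobenzoate F1. F1 is solvolysed under the classical buffered conditions for bicyclo[n.1.0]alkan-2-yl esters (aqueous acetone, 2,6-lutidine, 60 °C) to the ring-expanded (E)-homoallylic C8 alcohol F2. F2 is acylated at once with methacrylic anhydride, Et3N and DMAP to give 24.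

Step 14. Intermolecular coupling may compete with closure of the nine-membered ring, and the ligand may control the aldehyde face at C1 incompletely. The fallback sets out from 20 and comes back at 21. It moves the stereocontrol from the C–C bond formation to a ketone reduction: the Ni/Cr cyclisation is run without chiral ligand (DMSO, slow addition) and gives 21 together with its C1 epimer F3. The mixture is oxidised with Dess–Martin periodinane to the Z enone F4. F4 is reduced with (R)-2-methyl-CBS-oxazaborolidine and catecholborane, with the trisubstituted alkenyl branch as the large group in the usual model, to 21.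

Step 19. Facial selectivity of the undirected peracid attack on the flexible ten-membered ring may be poor, and Baeyer–Villiger oxidation of the enal may compete. The fallback sets out from 26 and comes back at 27 without new compounds. It replaces the undirected peracid by a hydroxyl-directed epoxidation with VO(acac)2 (cat.) and t-BuOOH in CH2Cl2. The homoallylic C3 hydroxyl binds vanadium and delivers oxygen to C1=C10 on its own (β) face, which is the 1β,10α-epoxide; the C4=C5 double bond is an electron-poor enal and should not react.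

**Further compounds**

F1 | step 16 | anti 3,5-dinitrobenzoate of 22 (ester at C1) | O=C1C(=C)[C@@H]2[C@@H]3C[C@]3(C)[C@@H](OC(=O)c3cc([N+](=O)[O-])cc([N+](=O)[O-])c3)C[C@H](O[Si](C)(C)C(C)(C)C)/C(CO[Si](C)(C)C(C)(C)C)=C\[C@H]2O1
F2 | step 16 | ring-expanded C8 alcohol (24 with OH in place of the methacrylate) | O[C@@H]1C/C(C)=C/C[C@H](O[Si](C)(C)C(C)(C)C)/C(CO[Si](C)(C)C(C)(C)C)=C\[C@H]2OC(=O)C(=C)[C@@H]21
F3 | step 14 | C1 epimer of 21 | O=C1C(=C)[C@@H]2/C=C(C)\[C@H](O)C[C@H](O[Si](C)(C)C(C)(C)C)/C(CO[Si](C)(C)C(C)(C)C)=C\[C@H]2O1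
F4 | step 14 | nine-membered Z enone (C1 ketone of 21) | O=C1C(=C)[C@@H]2/C=C(C)\C(=O)C[C@H](O[Si](C)(C)C(C)(C)C)/C(CO[Si](C)(C)C(C)(C)C)=C\[C@H]2O1
F0 | step 19 | none | none
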